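The pitfall in this flask is to read the vanished solid as a finished reaction. In the epsilon flask, solid substrate stands at 0% by 1.33 min, yet target levels off far below the full charge.

| flask | solid substrate | partner | temperature | remark | time |
|---|---|---|---|---|---|
| epsilon | 20 mM | 21 mM | 110 °C | the very flask that is asked about, followed so far |  |
| alpha | 20 mM | 42 mM | 95 °C | run made earlier |  |
| flask | 20 mM | 21.0 mM | 110 °C |  | 12 min |

- epsilon (time / min: target / %, solid substrate / %): 1.33: 47, 0; 2.50: 55, 2; 4.00: 57, 1; 5.00: 56, 0; 6.00: 56, 1; 8.00: 55, 1
- alpha (time / min: target / %, solid substrate / %): 2.00: 68, 2; 5.00: 89, 0; 8.00: 95, 0; 12.0: 93, 0; 20.0: 98, 1; 25.0: 94, 2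

(readings scatter by 1.5 percentage points)

- ochre: change nothing and wait 4.0 min more
- violet: at 12 min add partner, 50.0% of the amount charged, then wait 4.0 min
- teal: at 12 min raise the temperature by 10 K, then wait 4.0 min

* target, in percent of the solid substrate first charged, at 12 min
* which option adds most target ("none" when 2 percentage points or less is all one gets) (ochre / violet / teal / none)
* target present, in percent of the solid substrate first charged, after ochre
* target present, in percent of the solid substrate first charged, after teal

From 4.00 min to 8.00 min the epsilon readings average 56.0%, or 11.2 mM of target, and we commit to that level for 12 min. The balance then leaves dissolved substrate, A, at 8.80 mM. Target stands level beside it, while the alpha run with 42 mM of partner climbs to 95%. So we assume no free partner in the flask at 12 min, and we expect ochre and teal to add nothing.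

Partner can go to target or to side product, and the step to target also needs A. Its share φ that became target, and the mean of A between the earliest reading and the level, are:

φ = 11.2 mM / 21 mM = 53.3%

Ā = 9.70 mM

a = Ā(1/φ − 1) = 8.49 mM

This a is the split concentration, the value of A at which partner goes equally to target and side product, the inverse of a selectivity factor. The share at any A is A/(A + a).

The weak link is carrying φ straight over to violet's dose of 10.5 mM, since A starts lower there than Ā and falls as the dose reacts. So we reckon the gain x with the mean A − x/2, pass after pass:

x = 5.34 mM, then 4.40 mM, then 4.59 mM

That is 23 percentage points, and the 4.0 min allowed matches the 4.00 min by which epsilon had levelled.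

The forecast gives 56% at 12 min, 56% after ochre and 56% after teal, and it chooses violet with “about +19 points”, which differs from our 23 points.

The flask gives 56.1% at 12 min, 56.1% after ochre, 56.1% after teal, and 21 points more with violet. Partner, the limiting reagent here, stands at 0% of its charge at 12.0 min. The dose meets A = 8.80 mM against a = 8.49 mM, so its earliest part goes to target at a share of 50.9%, about half.

    partner → side product (k = 0.0110 /s, Ea = 96.0 kJ/mol)
    dissolved substrate + partner → target (k = 1.20 /M/s, Ea = 79.0 kJ/mol)
    solid product ⇌ target, rate k3*(cs3 - [target]) while solid is left; crystals form when [target] > cs3 (solubility = 9.60 mM, k = 3.00 /s)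
    solid substrate ⇌ dissolved substrate, rate k4*(cs4 - [dissolved substrate]) while solid is left; crystals form when [dissolved substrate] > cs4 (solubility = 14.0 mM, k = 0.170 /s)
    (constants at 110 °C)

The neighbour holds 13 mM of partner, less than the flask, so Ā does not carry over: we keep a and take for A the solid substrate charged minus the target x, pass after pass:

x = 7.88 mM, then 7.65 mM, then 7.71 mM

That is 38.5% of the charge, and the neighbour's computed value is 36.3%.

The earlier runs and the new flask were computed from invented constants, noise included.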